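**Plan**

- Numbering used below is that of the daucane skeleton: C1 angular-methyl carbon, C2/C3 ring CH2, C4 isopropyl carbinol, C5 ring-fusion CH, C6 ester carbon, C7 ring CH2, C8=C9 alkene, C10 allylic carbinol.
- Retrosynthesis cuts, in order: the C6–O ester, the C4–isopropyl bond, the C6–O bond (as C–B on an enone), then C1–C5 and C6–C7 together, then C4–C5 (Weinreb ketone synthesis) and C2=C3 (HWE), and last the cyclopropane.
- Enabling feature: in the seven-membered ring, C1–C10–C9=C8–C7 is a ring-opened vinylcyclopropane (C1–C9 bond closed, C7=C8 as an isopropenyl group), C5–C6 is a two-carbon π unit, and the cyclopentane carbons C2–C3–C4 are the tether joining them.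
- Forward: Z-dienol → all-cis siloxy vinylcyclopropane → chain extension on C1 to an ynone → Rh(I) [5+2] closes the five- and the seven-membered ring in one operation → C6 oxygenation, isopropyl addition, esterification, desilylation.
- Stereochemistry: C1 and C10 come from a ligand-controlled zinco-cyclopropanation (Z geometry and zinc chelation give the all-cis ring) and are carried through the cycloaddition with retention. C6, C5 and C4 are then set on the bicycle, anti to the C1 methyl group (C5 by equilibration).

Key step: step 10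

Assumption: the sense of induction in step 3 follows the usual Charette dioxaborolane model; if intermediate 7 proves enantiomeric, the (4R,5R)-ligand is used instead.

**Route**

Step 1
Reactants: 1 methacrolein; 2 ethyl 2-[bis(2,2,2-trifluoroethoxy)phosphoryl]propanoate
Product: 3 ethyl (2Z)-2,4-dimethylpenta-2,4-dienoate
Conditions: KHMDS, 18-crown-6, THF, −78 °C
Reagents that add atoms: none
Why: Still–Gennari olefination, in which the electron-poor phosphonate makes elimination from the kinetic adduct fast, so the ester and the isopropenyl group should end up cis (Z).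

Step 2
Reactants: 3 ethyl (2Z)-2,4-dimethylpenta-2,4-dienoate
Product: 4 (2Z)-2,4-dimethylpenta-2,4-dien-1-ol
Conditions: DIBAL-H (2.2 equiv), CH2Cl2, −78 °C; Rochelle salt work-up
Reagents that add atoms: none
Why: DIBAL-H 1,2-reduction of an unsaturated ester should leave the diene and its Z geometry untouched.

Step 3
Reactants: 4 (2Z)-2,4-dimethylpenta-2,4-dien-1-ol; 5 iodoform
Product: 7 (1R,2R,3R)-2-(hydroxymethyl)-2-methyl-3-(prop-1-en-2-yl)cyclopropan-1-ol (OH, CH2OH and isopropenyl all cis), via cyclic borinate 6 (not isolated)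
Conditions: EtZnI (from Et2Zn + I2), (4S,5S)-2-butyl-N,N,N′,N′-tetramethyl-1,3,2-dioxaborolane-4,5-dicarboxamide (1.2 equiv), CH2Cl2, −40 → 0 °C; then NaBO3·4H2O, THF/H2O, 0 °C
Reagents that add atoms: (4S,5S)-2-butyl-N,N,N′,N′-tetramethyl-1,3,2-dioxaborolane-4,5-dicarboxamide (CCCCB1O[C@H](C(=O)N(C)C)[C@H](O1)C(=O)N(C)C); sodium perborate ([Na+].[Na+].O[B-]1(O)OO[B-](O)(O)OO1)
Why: Charette zinco-cyclopropanation, in which the gem-dizinc carbenoid is delivered only to the allylic C=C, the Z alkene places isopropenyl cis to CH2OH, the new C–Zn bond is held cis to the CH2O group by chelation and is exchanged to boron and oxidised with retention, and the dioxaborolane selects the face.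

Step 4
Reactants: 7 cyclopropane diol
Product: 8 bis(triethylsilyl) ether of 7
Conditions: TESCl (2.4 equiv), imidazole, CH2Cl2, 0 °C
Reagents that add atoms: chlorotriethylsilane (CC[Si](Cl)(CC)CC)
Why: Standard silylation of both hydroxyls, which also protects the cyclopropanol from base-induced ring opening.

Step 5
Reactants: 8 bis(triethylsilyl) ether
Product: 9 (1S,2R,3R)-1-methyl-2-(prop-1-en-2-yl)-3-(triethylsilyloxy)cyclopropane-1-carbaldehyde
Conditions: (COCl)2, DMSO, CH2Cl2, −78 → −30 °C; Et3N; used cold and at once
Reagents that add atoms: none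
Why: Swern conditions cleave and oxidise a primary TES ether directly to the aldehyde while a secondary TES ether survives, and the C10 siloxy group syn to both π groups should block the boat geometry needed for retro-Claisen ring opening.

Step 6
Reactants: 9 cyclopropanecarbaldehyde; 10 trimethyl phosphonoacetate
Product: 11 methyl (2E)-3-[1-methyl-2-(prop-1-en-2-yl)-3-(triethylsilyloxy)cyclopropyl]prop-2-enoate (ring configuration as in 9)
Conditions: LiCl, DBU, MeCN, 0 °C; carried on without delay
Reagents that add atoms: none
Why: Masamune–Roush Horner–Wadsworth–Emmons olefination gives the E-enoate under mild base, and the syn C10 substituent should likewise retard the cis-divinylcyclopropane Cope rearrangement.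

Step 7
Reactants: 11 enoate
Product: 12 methyl 3-[1-methyl-2-(prop-1-en-2-yl)-3-(triethylsilyloxy)cyclopropyl]propanoate
Conditions: Cu(OAc)2 (5 mol %), 1,2-bis(diphenylphosphino)benzene (5 mol %), (EtO)2MeSiH, t-BuOH, toluene, 0 °C → rt
Reagents that add atoms: none
Why: Copper hydride conjugate reduction (Stryker type) should deliver hydride only to the enoate β-carbon and leave the isopropenyl group, the cyclopropane and the silyl ether.

Step 8
Reactants: 12 saturated ester
Product: 13 Weinreb amide, N-methoxy-N-methyl-3-[1-methyl-2-(prop-1-en-2-yl)-3-(triethylsilyloxy)cyclopropyl]propanamide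
Conditions: MeNH(OMe)·HCl, LiHMDS, THF, −78 → −10 °C
Reagents that add atoms: N,O-dimethylhydroxylamine hydrochloride (CNOC.Cl)
Why: Aminolysis of the methyl ester by the lithium amide of N,O-dimethylhydroxylamine gives the Weinreb amide.

Step 9
Reactants: 13 Weinreb amide; 14 ethynylmagnesium bromide
Product: 15 ynone, 5-[1-methyl-2-(prop-1-en-2-yl)-3-(triethylsilyloxy)cyclopropyl]pent-1-yn-3-one
Conditions: THF, 0 °C; cold aqueous NaHSO4 quench
Reagents that add atoms: none
Why: Weinreb ketone synthesis, in which the chelated tetrahedral adduct stops at mono-addition and releases the terminal ynone on quench.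

Step 10
Reactants: 15 ynone
Product: 16 (1S,10R)-10-(triethylsilyloxy)-11,12,13-trinordauca-5,8-dien-4-one (hydroazulene dienone: C4 ketone in the five-membered ring, C5=C6 and C8=C9 in the seven-membered ring, C1 methyl trans to C10–O)
Conditions: [Rh(CO)2Cl]2 (5 mol %), 1,2-dichloroethane, 70 °C
Reagents that add atoms: none
Why: Proposed new method: Rh(I), chelated by the ynone π bond and the cis isopropenyl group, should insert into the C1–C9 cyclopropane bond with retention at C1 to give a σ-alkyl/η3-allyl rhodacycle (Rh–C1, allyl C9–C8–C7), the tethered alkyne then inserts syn into Rh–C1, and C(sp2)–C(sp3) reductive elimination joins C6 to the allyl terminus C7. The closest known reaction type is the Rh(I)-catalysed intramolecular [5+2] cycloaddition of vinylcyclopropanes with tethered 2π partners, in particular of cis-2-ene-vinylcyclopropanes whose tether sits on the ring carbon next to the vinyl-bearing one; an ynone partner, a quaternary tether carbon and a siloxy group on the third ring carbon have not been combined in it. The cyclopentenone ring closes by 5-exo-dig carbometallation (C1–C5) and the cyclohepta-1,4-diene ring by reductive elimination at the distal end of the allyl unit (C6–C7), which leaves C8=C9 as the ring Z-alkene. No new stereocentre arises: C1 keeps its configuration through two retentive organometallic steps and C10 is a spectator, so the cyclopropane configuration becomes that of the quaternary centre and the allylic ether. The step needs cleavage of C1–C9 rather than the donor-substituted C9–C10 bond and [5+2] rather than [3+2] closure; the three-atom tether can bring the alkyne only to the C1–C9 edge, the cis arrangement of tether and isopropenyl group favours the seven-membered reductive elimination, and β-hydride loss from C1–Rh is disfavoured inside the metallacycle.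

Step 11
Reactants: 16 dienone
Product: 18 (1S,5S,6S,10R)-6-hydroxy-10-(triethylsilyloxy)-11,12,13-trinordauc-8-en-4-one (trans-fused), via boryl ketone 17 (not isolated)
Conditions: CuCl (5 mol %), Xantphos (5 mol %), NaOt-Bu (10 mol %), B2pin2, MeOH, THF, rt; then NaBO3·4H2O, THF/H2O, rt
Reagents that add atoms: bis(pinacolato)diboron (CC1(C)OB(OC1(C)C)B1OC(C)(C)C(C)(C)O1); sodium perborate ([Na+].[Na+].O[B-]1(O)OO[B-](O)(O)OO1)
Why: Copper-catalysed conjugate borylation places boron on the enone β-carbon C6, expected anti to the C1 methyl group, C–B oxidation proceeds with retention, and C5 (α to the ketone) should settle by protonation/equilibration in the trans ring fusion.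

Step 12
Reactants: 18 hydroxy ketone; 19 isopropylmagnesium chloride
Product: 20 (1S,4R,5S,6S,10R)-10-(triethylsilyloxy)dauc-8-ene-4,6-diol
Conditions: anhydrous CeCl3, THF, −78 °C (excess reagent; the first equivalent deprotonates C6–OH)
Reagents that add atoms: none
Why: Organocerium 1,2-addition (Imamoto conditions suppress enolisation and β-hydride reduction) should occur on the C4 face anti to the axial C1 methyl group of the trans-fused ring, placing the new hydroxyl cis to that methyl.

Step 13
Reactants: 20 diol; 21 4-methoxybenzoyl chloride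
Product: 22 (1S,4R,5S,6S,10R)-4-hydroxy-10-(triethylsilyloxy)dauc-8-en-6-yl 4-methoxybenzoate
Conditions: DMAP, Et3N, CH2Cl2, 0 °C → rt
Reagents that add atoms: none
Why: DMAP-catalysed acylation should take the secondary C6–OH and leave the tertiary C4–OH, with C10 still silylated.

Step 14
Reactants: 22 silyl ether
Product: 23 (1S,4R,5S,6S,10R)-4,10-dihydroxydauc-8-en-6-yl 4-methoxybenzoate (target)
Conditions: HF·pyridine, pyridine, THF, 0 °C
Reagents that add atoms: none
Why: Buffered fluoride desilylation should free the allylic C10–OH without touching the aryl ester or the tertiary alcohol.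

**Compound list**

1 | methacrolein | C=C(C)C=O | starting material
2 | ethyl 2-[bis(2,2,2-trifluoroethoxy)phosphoryl]propanoate | CCOC(=O)C(C)P(=O)(OCC(F)(F)F)OCC(F)(F)F | starting material
3 | ethyl (2Z)-2,4-dimethylpenta-2,4-dienoate | CCOC(=O)/C(C)=C\C(C)=C | intermediate
4 | (2Z)-2,4-dimethylpenta-2,4-dien-1-ol | OC/C(C)=C\C(C)=C | intermediate
5 | iodoform | IC(I)I | starting material
6 | cyclic borinate, 2-butyl-5-methyl-6-(prop-1-en-2-yl)-3-oxa-2-borabicyclo[3.1.0]hexane (B on C10, O on the CH2 at C1) | CCCCB1OC[C@@]2(C)[C@@H](C(C)=C)[C@@H]12 | intermediate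
7 | (1R,2R,3R)-2-(hydroxymethyl)-2-methyl-3-(prop-1-en-2-yl)cyclopropan-1-ol | OC[C@@]1(C)[C@@H](C(C)=C)[C@H]1O | intermediate
8 | bis(triethylsilyl) ether of 7 | CC[Si](CC)(CC)OC[C@@]1(C)[C@@H](C(C)=C)[C@H]1O[Si](CC)(CC)CC | intermediate
9 | (1S,2R,3R)-1-methyl-2-(prop-1-en-2-yl)-3-(triethylsilyloxy)cyclopropane-1-carbaldehyde | O=C[C@@]1(C)[C@@H](C(C)=C)[C@H]1O[Si](CC)(CC)CC | intermediate
10 | trimethyl phosphonoacetate | COC(=O)CP(=O)(OC)OC | starting material
11 | methyl (2E)-3-[1-methyl-2-(prop-1-en-2-yl)-3-(triethylsilyloxy)cyclopropyl]prop-2-enoate | COC(=O)/C=C/[C@@]1(C)[C@@H](C(C)=C)[C@H]1O[Si](CC)(CC)CC | intermediate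
12 | methyl 3-[1-methyl-2-(prop-1-en-2-yl)-3-(triethylsilyloxy)cyclopropyl]propanoate | COC(=O)CC[C@@]1(C)[C@@H](C(C)=C)[C@H]1O[Si](CC)(CC)CC | intermediate
13 | N-methoxy-N-methyl-3-[1-methyl-2-(prop-1-en-2-yl)-3-(triethylsilyloxy)cyclopropyl]propanamide | CON(C)C(=O)CC[C@@]1(C)[C@@H](C(C)=C)[C@H]1O[Si](CC)(CC)CC | intermediate
14 | ethynylmagnesium bromide | C#C[Mg]Br | starting material
15 | 5-[1-methyl-2-(prop-1-en-2-yl)-3-(triethylsilyloxy)cyclopropyl]pent-1-yn-3-one | C#CC(=O)CC[C@@]1(C)[C@@H](C(C)=C)[C@H]1O[Si](CC)(CC)CC | intermediate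
16 | (1S,10R)-10-(triethylsilyloxy)-11,12,13-trinordauca-5,8-dien-4-one | O=C1CC[C@]2(C)[C@H](O[Si](CC)(CC)CC)C=C(C)CC=C12 | intermediate
17 | 6-(pinacolatoboryl)-10-(triethylsilyloxy)-11,12,13-trinordauc-8-en-4-one (B where the C6 oxygen will be) | CC1(C)OB(OC1(C)C)[C@H]2CC(C)=C[C@@H](O[Si](CC)(CC)CC)[C@@]3(C)CCC(=O)[C@H]23 | intermediate
18 | (1S,5S,6S,10R)-6-hydroxy-10-(triethylsilyloxy)-11,12,13-trinordauc-8-en-4-one | O[C@H]1CC(C)=C[C@@H](O[Si](CC)(CC)CC)[C@@]2(C)CCC(=O)[C@H]12 | intermediate
19 | isopropylmagnesium chloride | CC(C)[Mg]Cl | starting material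
20 | (1S,4R,5S,6S,10R)-10-(triethylsilyloxy)dauc-8-ene-4,6-diol | O[C@H]1CC(C)=C[C@@H](O[Si](CC)(CC)CC)[C@@]2(C)CC[C@@](O)(C(C)C)[C@H]12 | intermediate
21 | 4-methoxybenzoyl chloride | COc1ccc(cc1)C(Cl)=O | starting material
22 | (1S,4R,5S,6S,10R)-4-hydroxy-10-(triethylsilyloxy)dauc-8-en-6-yl 4-methoxybenzoate | COc1ccc(C(=O)O[C@H]2CC(C)=C[C@@H](O[Si](CC)(CC)CC)[C@@]3(C)CC[C@@](O)(C(C)C)[C@H]23)cc1 | intermediate
23 | (1S,4R,5S,6S,10R)-4,10-dihydroxydauc-8-en-6-yl 4-methoxybenzoate | COc1ccc(C(=O)O[C@H]2CC(C)=C[C@@H](O)[C@@]3(C)CC[C@@](O)(C(C)C)[C@H]23)cc1 | target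

**Step count and risks**

Total steps: 14. Longest linear sequence: 14 (from methacrolein).

Steps most likely to fail:

Step 10 (Proposed new method). Rhodium may insert into the donor-substituted C9–C10 bond instead of C1–C9, or the terminal ynone may be lost to alkyne oligomerisation before it inserts into the hindered tertiary alkyl–rhodium bond. The fallback uses an alkene as the 2π partner, the substrate class on which this tether arrangement is documented, and restores the double bond afterwards. It sets out from Weinreb amide 13 and comes back at dienone 16. Vinylmagnesium bromide converts 13 into the vinyl ketone F1. The Rh(I)-catalysed [5+2] cycloaddition of this cis-2-ene-vinylcyclopropane ([Rh(CO)2Cl]2, toluene, 80–110 °C) should give the saturated bicyclic ketone F2, of which either C5 epimer serves. Thermodynamic enolisation towards C5 (TMSOTf, Et3N) gives the silyl enol ether F3, and Saegusa–Ito oxidation (Pd(OAc)2, MeCN) removes H-6 to give 16.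

Step 11. Boron may be delivered to C6 with poor facial selectivity, and the enolate may be protonated to the cis ring fusion, which would also misdirect step 12. The fallback sets C4 first and C5/C6 last by equilibration and hydroxyl-directed reduction. It sets out from dienone 16 and comes back at diol 20. Addition of i-PrMgCl/CeCl3 to 16, anti to the C1 methyl and independent of C5, gives the tertiary allylic alcohol F4. Hydroxyl-directed epoxidation (VO(acac)2, t-BuOOH) gives the epoxy alcohol F5. Reductive opening with Cp2TiCl and 1,4-cyclohexadiene, via the tertiary C5 radical, gives the 1,3-diol F6. Dess–Martin oxidation of the secondary alcohol, with DBU equilibration at C5, gives the trans-fused hydroxy ketone F7. Anti-selective reduction with Me4NBH(OAc)3, directed by the C4 hydroxyl, then gives 20.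

Step 12. The branched Grignard reagent may enolise or reduce the hindered ketone, or the β-alkoxide may open by retro-aldol cleavage. The fallback uses an sp2 nucleophile without β-hydrogens followed by chemoselective hydrogenation. It sets out from hydroxy ketone 18 and comes back at diol 20. Isopropenylmagnesium bromide/CeCl3 gives the isopropenyl carbinol F8, and hydrogenation with Wilkinson's catalyst (H2, (Ph3P)3RhCl, benzene) should reduce only the 1,1-disubstituted alkene to give 20.

**Further compounds**

F1 | step 10 | 5-[1-methyl-2-(prop-1-en-2-yl)-3-(triethylsilyloxy)cyclopropyl]pent-1-en-3-one | C=CC(=O)CC[C@@]1(C)[C@@H](C(C)=C)[C@H]1O[Si](CC)(CC)CC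
F2 | step 10 | 10-(triethylsilyloxy)-11,12,13-trinordauc-8-en-4-one (C5 epimers) | O=C1CC[C@]2(C)[C@H](O[Si](CC)(CC)CC)C=C(C)CCC12
F3 | step 10 | 4-(trimethylsilyloxy)-10-(triethylsilyloxy)-11,12,13-trinordauca-4,8-diene | C[Si](C)(C)OC1=C2CCC(C)=C[C@@H](O[Si](CC)(CC)CC)[C@@]2(C)CC1
F4 | step 11 | 10-(triethylsilyloxy)dauca-5,8-dien-4-ol | CC(C)[C@]1(O)CC[C@]2(C)[C@H](O[Si](CC)(CC)CC)C=C(C)CC=C12
F5 | step 11 | 5,6-epoxy-10-(triethylsilyloxy)dauc-8-en-4-ol (epoxide syn to 4-OH) | CC(C)[C@]1(O)CC[C@]2(C)[C@H](O[Si](CC)(CC)CC)C=C(C)C[C@H]3O[C@@]123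
F6 | step 11 | 6-epi-10-(triethylsilyloxy)dauc-8-ene-4,6-diol (C5 epimers) | CC(C)[C@]1(O)CC[C@]2(C)[C@H](O[Si](CC)(CC)CC)C=C(C)C[C@@H](O)C12
F7 | step 11 | 4-hydroxy-10-(triethylsilyloxy)dauc-8-en-6-one (trans-fused) | CC(C)[C@]1(O)CC[C@]2(C)[C@H](O[Si](CC)(CC)CC)C=C(C)CC(=O)[C@@H]12
F8 | step 12 | 10-(triethylsilyloxy)dauca-8,11-diene-4,6-diol (isopropenyl in place of isopropyl) | O[C@H]1CC(C)=C[C@@H](O[Si](CC)(CC)CC)[C@@]2(C)CC[C@@](O)(C(C)=C)[C@H]12
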